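The decalin is traced back to ring B alone. With a ketone at C5, C9 and C10 are the β- and α-carbons of a cyclohexenone, so the C8–C9–C10 stereotriad is built on (S)-3,4-dimethylcyclohex-2-enone in one flask: copper-catalysed 1,4-addition of the 2,3,5,6-tetramethoxybenzyl Grignard reagent forms C9–C11 anti to the 8-methyl group, and the regiodefined enolate is alkylated at C10 by 5-iodo-2-methylpent-1-ene (C10–C1) anti to the arylmethyl group. The C5 ketone then becomes the C5=C6 enol triflate for a reductive 6-exo Heck closure of ring A that creates the C4 gem-dimethyl carbon; oxidation and selective hydrolysis give the hydroxyquinone.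

Key step: step 8

Numbering: drimane numbering is used for the decalin (ring A = C1–C5 and C10, ring B = C5–C10, C11 = benzylic CH2); the target is (8S,9R,10S), with C8 fixed in step 1 and C9 and C10 created in step 8.

Assumption: lithium (R,R)-bis(1-phenylethyl)amide is taken to give the (S)-enol silane, the sense known for 4-alkylcyclohexanones; if the opposite sense is found, the (S,S)-amide is used and nothing else changes.

Remark: the enantiomeric excess reached in step 1 is carried to the target unchanged; it is to be checked at enone 5 and, if needed, raised by preparative chiral chromatography of 5 or by recrystallization of a later solid.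

Step 1
Reactants: 1 4-methylcyclohexanone
Product: 2 (S)-trimethyl[(4-methylcyclohex-1-en-1-yl)oxy]silane
Conditions: Li[(R,R)-N(CH(CH3)Ph)2] (from the amine and n-BuLi), Me3SiCl (internal quench), THF, −100 °C
Reagents that add atoms: chlorotrimethylsilane, C[Si](C)(C)Cl
Why: Enantioselective deprotonation (desymmetrization) of the prochiral ketone by the C2-symmetric chiral lithium amide under internal silyl quench distinguishes the enantiotopic α-methylene groups and so fixes the future C8 stereocenter as the (S)-enol silane.

Step 2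
Reactants: 2 (S)-trimethyl[(4-methylcyclohex-1-en-1-yl)oxy]silane
Product: 3 (S)-4-methylcyclohex-2-en-1-one
Conditions: Pd(OAc)2 (1.0 equiv), MeCN, rt
Reagents that add atoms: none
Why: Saegusa–Ito oxidation, in which C-palladation of the enol silane and β-hydride elimination give the enone regiospecifically under neutral conditions that leave the γ-stereocenter untouched.

Step 3
Reactants: 3 (S)-4-methylcyclohex-2-en-1-one
Product: 5 (S)-3,4-dimethylcyclohex-2-en-1-one, via silyl enol ether 4 (not isolated)
Conditions: Me2CuLi (from MeLi and CuI), Me3SiCl, Et2O, −78 °C; Et3N, pentane, filter, concentrate; Pd(OAc)2 (1.0 equiv), MeCN, rt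
Reagents that add atoms: lithium dimethylcuprate, [Li+].C[Cu-]C
Why: Cuprate conjugate addition with silyl trapping gives the regiodefined enol silane (methyl trans to the 4-methyl group), and Saegusa–Ito oxidation of the crude material restores the enone, so the new methyl-bearing carbon becomes sp2 and only the C4 stereocenter remains.

Step 4
Reactants: 6 1,2,4,5-tetramethoxybenzene
Product: 7 (2,3,5,6-tetramethoxyphenyl)methanol
Conditions: n-BuLi, TMEDA, THF, 0 °C; (CH2O)n, 0 °C → rt; H2O
Reagents that add atoms: formaldehyde (as paraformaldehyde), C=O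
Why: Directed ortho-metalation removes a ring hydrogen flanked by two methoxy groups (both are equivalent), and the aryllithium is hydroxymethylated by formaldehyde.

Step 5
Reactants: 7 (2,3,5,6-tetramethoxyphenyl)methanol
Product: 8 3-(chloromethyl)-1,2,4,5-tetramethoxybenzene
Conditions: SOCl2, pyridine, CH2Cl2, 0 °C
Reagents that add atoms: thionyl chloride, O=S(Cl)Cl
Why: Chlorodehydroxylation of the benzylic alcohol through its chlorosulfite, with pyridine keeping HCl away from the electron-rich ring.

Step 6
Reactants: 8 3-(chloromethyl)-1,2,4,5-tetramethoxybenzene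
Product: 9 (2,3,5,6-tetramethoxyphenyl)methylmagnesium chloride (titrated THF solution, used at once)
Conditions: Mg turnings (excess, activated), THF, 0 °C, slow addition, high dilution
Reagents that add atoms: magnesium, [Mg]
Why: Grignard formation by insertion of magnesium into the benzylic C–Cl bond, with the chloride, dilution, slow addition and low temperature chosen to suppress Wurtz homocoupling.

Step 7
Reactants: 10 4-methylpent-4-en-1-ol
Product: 11 5-iodo-2-methylpent-1-ene
Conditions: I2, PPh3, imidazole, CH2Cl2, 0 °C → rt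
Reagents that add atoms: iodine, II
Why: Appel-type iodination, in which iodide displaces the oxyphosphonium group of the primary alcohol by SN2 without touching the 1,1-disubstituted alkene.

Step 8
Reactants: 5 (S)-3,4-dimethylcyclohex-2-en-1-one; 9 (2,3,5,6-tetramethoxyphenyl)methylmagnesium chloride; 11 5-iodo-2-methylpent-1-ene
Product: 14 (2S,3R,4S)-3,4-dimethyl-2-(4-methylpent-4-en-1-yl)-3-[(2,3,5,6-tetramethoxyphenyl)methyl]cyclohexan-1-one, via silyl enol ether 12 (not isolated), via lithium enolate 13 (not isolated)
Conditions: 9 (1.5 equiv, slow addition), CuBr·SMe2 (10 mol%), Me3SiCl, HMPA, THF, −78 → −40 °C; Et3N, pentane, filter, evaporate; MeLi (1.0 equiv), THF, 0 °C; 11 (3 equiv), HMPA, −78 → 0 °C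
Reagents that add atoms: none
Why: Transmetalation of 9 gives a benzylcopper species whose Me3SiCl/HMPA-assisted 1,4-addition to the β,β-disubstituted enone forms C9–C11 and traps the enolate regiospecifically as enol silane 12; after removal of salts and excess Me3SiCl, MeLi cleaves the O–Si bond to lithium enolate 13 (with Me4Si), which is C-alkylated by iodide 11 in an SN2 step to form C10–C1. The closest known reaction type is the tandem organocopper conjugate addition/enolate alkylation (three-component coupling) of cycloalkenones; no ring is closed. C9 is set by 1,2-induction from C8: the 4-methyl group of 5 sits pseudoaxial to avoid allylic strain with the 3-methyl group and the copper reagent attacks axially on the opposite face, which leaves the 8- and 9-methyl groups cis and C11 on the other side. C10 is set by the new quaternary centre: the iodide approaches the enolate axially and anti to the bulky arylmethyl group, so C1 ends cis to the 9-methyl group and H10 cis to C11; this is also the epimer with the side chain equatorial, so any C10 epimer can be enriched toward 14 with NaOMe/MeOH before step 9. The step needs 1,4- over 1,2-addition, secured by copper catalysis with Me3SiCl and slow addition of 9, and alkylation at C10 and not C6, secured because the enolate arises only from 12 and meets excess 11 in HMPA before proton transfer can move it. MeLi is held to one equivalent so that the aryl C–H between two methoxy groups is not metalated.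

Step 9
Reactants: 14 (2S,3R,4S)-3,4-dimethyl-2-(4-methylpent-4-en-1-yl)-3-[(2,3,5,6-tetramethoxyphenyl)methyl]cyclohexan-1-one
Product: 15 (4S,5R,6S)-4,5-dimethyl-6-(4-methylpent-4-en-1-yl)-5-[(2,3,5,6-tetramethoxyphenyl)methyl]cyclohex-1-en-1-yl trifluoromethanesulfonate
Conditions: LiN(i-Pr)2, THF, −78 °C; PhNTf2, −78 °C → rt
Reagents that add atoms: N-phenylbis(trifluoromethanesulfonimide), O=S(=O)(N(c1ccccc1)S(=O)(=O)C(F)(F)F)C(F)(F)F
Why: Kinetic enolization removes a proton from the unhindered C6 methylene and not from the C10 methine beside the quaternary carbon, and O-triflation of that enolate gives the C5=C6 enol triflate with C10 untouched.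

Step 10
Reactants: 15 (4S,5R,6S)-4,5-dimethyl-6-(4-methylpent-4-en-1-yl)-5-[(2,3,5,6-tetramethoxyphenyl)methyl]cyclohex-1-en-1-yl trifluoromethanesulfonate
Product: 16 1,2,4,5-tetramethoxy-3-{[(1R,2S,8aS)-1,2,5,5-tetramethyl-1,2,3,5,6,7,8,8a-octahydronaphthalen-1-yl]methyl}benzene
Conditions: Pd(OAc)2 (10 mol%), PPh3 (20 mol%), HCO2Na, Et4NCl, DMF, 80 °C
Reagents that add atoms: none
Why: Reductive Heck cyclization, in which oxidative addition of the vinyl triflate to zerovalent palladium and 6-exo-trig carbopalladation of the 1,1-disubstituted alkene form C4–C5 and ring A, and the neopentylpalladium, having no β-hydrogen, is reduced by the sparingly soluble formate to the second C4 methyl group with the C5=C6 alkene retained and no new stereocenter.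

Step 11
Reactants: 16 1,2,4,5-tetramethoxy-3-{[(1R,2S,8aS)-1,2,5,5-tetramethyl-1,2,3,5,6,7,8,8a-octahydronaphthalen-1-yl]methyl}benzene
Product: 17 2,5-dimethoxy-3-{[(1R,2S,8aS)-1,2,5,5-tetramethyl-1,2,3,5,6,7,8,8a-octahydronaphthalen-1-yl]methyl}cyclohexa-2,5-diene-1,4-dione
Conditions: (NH4)2Ce(NO3)6, MeCN/H2O, 0 °C
Reagents that add atoms: water, O
Why: Oxidative demethylation of a para-dimethoxyarene by tetravalent cerium gives the para-quinone, the two possible para-quinones being identical by the symmetry of the ring and the isolated trisubstituted alkene being inert to the oxidant at this temperature.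

Step 12
Reactants: 17 2,5-dimethoxy-3-{[(1R,2S,8aS)-1,2,5,5-tetramethyl-1,2,3,5,6,7,8,8a-octahydronaphthalen-1-yl]methyl}cyclohexa-2,5-diene-1,4-dione
Product: 18 2-hydroxy-5-methoxy-3-{[(1R,2S,8aS)-1,2,5,5-tetramethyl-1,2,3,5,6,7,8,8a-octahydronaphthalen-1-yl]methyl}cyclohexa-2,5-diene-1,4-dione (CNP0348245.1)
Conditions: KOH, MeOH/H2O, rt; then aq. HCl
Reagents that add atoms: potassium hydroxide, [K+].[OH-]
Why: Addition–elimination hydrolysis of a vinylogous ester, in which hydroxide replaces the methoxy group beside the alkyl-bearing carbon (twisted out of conjugation and so the more electrophilic) while the coplanar methoxy group beside the ring C–H survives and the vinylogous carboxylate formed resists a second hydrolysis.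

Compound list
1 | 4-methylcyclohexanone | CC1CCC(=O)CC1 | starting material
2 | (S)-trimethyl[(4-methylcyclohex-1-en-1-yl)oxy]silane | C[Si](C)(C)OC1=CC[C@@H](C)CC1 | intermediate
3 | (S)-4-methylcyclohex-2-en-1-one | O=C1C=C[C@@H](C)CC1 | intermediate
4 | trimethyl{[(3R,4S)-3,4-dimethylcyclohex-1-en-1-yl]oxy}silane | C[Si](C)(C)OC1=C[C@H](C)[C@@H](C)CC1 | intermediate (not isolated)
5 | (S)-3,4-dimethylcyclohex-2-en-1-one | O=C1C=C(C)[C@@H](C)CC1 | intermediate
6 | 1,2,4,5-tetramethoxybenzene | COc1cc(OC)c(OC)cc1OC | starting material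
7 | (2,3,5,6-tetramethoxyphenyl)methanol | COc1cc(OC)c(OC)c(CO)c1OC | intermediate
8 | 3-(chloromethyl)-1,2,4,5-tetramethoxybenzene | COc1cc(OC)c(OC)c(CCl)c1OC | intermediate
9 | (2,3,5,6-tetramethoxyphenyl)methylmagnesium chloride | COc1cc(OC)c(OC)c(C[Mg]Cl)c1OC | intermediate
10 | 4-methylpent-4-en-1-ol | C=C(C)CCCO | starting material
11 | 5-iodo-2-methylpent-1-ene | C=C(C)CCCI | intermediate
12 | trimethyl({(3R,4S)-3,4-dimethyl-3-[(2,3,5,6-tetramethoxyphenyl)methyl]cyclohex-1-en-1-yl}oxy)silane | COc1cc(OC)c(OC)c(C[C@@]2(C)C=C(O[Si](C)(C)C)CC[C@@H]2C)c1OC | intermediate (not isolated)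
13 | lithium (3R,4S)-3,4-dimethyl-3-[(2,3,5,6-tetramethoxyphenyl)methyl]cyclohex-1-en-1-olate | COc1cc(OC)c(OC)c(C[C@@]2(C)C=C([O-])CC[C@@H]2C)c1OC.[Li+] | intermediate (not isolated)
14 | (2S,3R,4S)-3,4-dimethyl-2-(4-methylpent-4-en-1-yl)-3-[(2,3,5,6-tetramethoxyphenyl)methyl]cyclohexan-1-one | COc1cc(OC)c(OC)c(C[C@@]2(C)[C@H](CCCC(C)=C)C(=O)CC[C@@H]2C)c1OC | intermediate
15 | (4S,5R,6S)-4,5-dimethyl-6-(4-methylpent-4-en-1-yl)-5-[(2,3,5,6-tetramethoxyphenyl)methyl]cyclohex-1-en-1-yl trifluoromethanesulfonate | COc1cc(OC)c(OC)c(C[C@@]2(C)[C@H](CCCC(C)=C)C(OS(=O)(=O)C(F)(F)F)=CC[C@@H]2C)c1OC | intermediate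
16 | 1,2,4,5-tetramethoxy-3-{[(1R,2S,8aS)-1,2,5,5-tetramethyl-1,2,3,5,6,7,8,8a-octahydronaphthalen-1-yl]methyl}benzene | COc1cc(OC)c(OC)c(C[C@@]2(C)[C@@H]3CCCC(C)(C)C3=CC[C@@H]2C)c1OC | intermediate
17 | 2,5-dimethoxy-3-{[(1R,2S,8aS)-1,2,5,5-tetramethyl-1,2,3,5,6,7,8,8a-octahydronaphthalen-1-yl]methyl}cyclohexa-2,5-diene-1,4-dione | COC1=CC(=O)C(OC)=C(C[C@@]2(C)[C@@H]3CCCC(C)(C)C3=CC[C@@H]2C)C1=O | intermediate
18 | 2-hydroxy-5-methoxy-3-{[(1R,2S,8aS)-1,2,5,5-tetramethyl-1,2,3,5,6,7,8,8a-octahydronaphthalen-1-yl]methyl}cyclohexa-2,5-diene-1,4-dione | COC1=CC(=O)C(O)=C(C[C@@]2(C)[C@@H]3CCCC(C)(C)C3=CC[C@@H]2C)C1=O | target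

Total step count: 12. Longest linear sequence: 8 steps (steps 1, 2, 3, 8, 9, 10, 11, 12 from 4-methylcyclohexanone; the arene branch, steps 4, 5, 6, 8–12, is equally long).

Steps most likely to fail

1. Step 8. The crowded β-carbon may take up the benzylcopper species slowly. The more likely failure is slow C-alkylation of the hindered enolate by the unactivated iodide, so that proton transfer moves the enolate toward C6 and over-alkylation sets in. The fallback sets out from lithium enolate 13 (made as in step 8) and returns to the route at 14. The enolate is quenched with allyl bromide, a far more reactive electrophile that should follow the same facial preference, to give (2S,3R,4S)-2-allyl-3,4-dimethyl-3-[(2,3,5,6-tetramethoxyphenyl)methyl]cyclohexan-1-one F1. Hydroboration of the terminal alkene with 9-BBN (THF, 0 °C → rt), expected to be much faster than reduction of the hindered ketone, gives (2S,3R,4S)-2-[3-(9-borabicyclo[3.3.1]nonan-9-yl)propyl]-3,4-dimethyl-3-[(2,3,5,6-tetramethoxyphenyl)methyl]cyclohexan-1-one F2. In the same flask, B-alkyl Suzuki–Miyaura coupling with 2-bromopropene (PdCl2(dppf), aq. K3PO4, DMF, 50 °C) installs the isopropenyl terminus and delivers 14.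

2. Step 10. Formate may reduce the vinylpalladium before ring closure, or the neopentylpalladium may attack the C5=C6 alkene in a 3-exo sense instead of being reduced.

3. Step 12. Hydroxide may fail to discriminate between the two methoxy groups (attack at the one beside the ring C–H, or at both), and the quinone may degrade in base. The fallback sets out from 17 and returns at 18. Exhaustive hydrolysis (excess aq. NaOH, EtOH, 50 °C, then HCl) gives 2,5-dihydroxy-3-{[(1R,2S,8aS)-1,2,5,5-tetramethyl-1,2,3,5,6,7,8,8a-octahydronaphthalen-1-yl]methyl}cyclohexa-2,5-diene-1,4-dione F3. One equivalent of Me3SiCHN2 (MeOH/toluene, 0 °C) should then O-methylate the more accessible hydroxyl beside the ring C–H, the hydroxyl flanked by the bulky alkyl group reacting more slowly, to give 18.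

Further compounds
F1 | step 8 | (2S,3R,4S)-2-allyl-3,4-dimethyl-3-[(2,3,5,6-tetramethoxyphenyl)methyl]cyclohexan-1-one | COc1cc(OC)c(OC)c(C[C@@]2(C)[C@H](CC=C)C(=O)CC[C@@H]2C)c1OC
F2 | step 8 | (2S,3R,4S)-2-[3-(9-borabicyclo[3.3.1]nonan-9-yl)propyl]-3,4-dimethyl-3-[(2,3,5,6-tetramethoxyphenyl)methyl]cyclohexan-1-one | COc1cc(OC)c(OC)c(C[C@@]2(C)[C@H](CCCB3C4CCCC3CCC4)C(=O)CC[C@@H]2C)c1OC
F3 | step 12 | 2,5-dihydroxy-3-{[(1R,2S,8aS)-1,2,5,5-tetramethyl-1,2,3,5,6,7,8,8a-octahydronaphthalen-1-yl]methyl}cyclohexa-2,5-diene-1,4-dione | OC1=CC(=O)C(O)=C(C[C@@]2(C)[C@@H]3CCCC(C)(C)C3=CC[C@@H]2C)C1=O
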